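Which ratio comes first? The asked time t over a loss time τ, where τ is the time by which monomer in chains, U, has decayed by one e-fold. The loss turnovers n are the square of t/τ, and U keeps exp(−n) of what was made.

| setting | teal | amber | green | noon | autumn | dusk |
|---|---|---|---|---|---|---|
| free monomer | 0.23 M | 0.23 M | 0.46 M | 0.23 M | 0.23 M | 0.23 M |
| transfer agent | 2.3 mM | 2.3 mM | 2.3 mM | 2.30 mM | 2.30 mM | 2.30 mM |
| pre-initiator | 1.5 mM | 6 mM | 3 mM | 3.0 mM | 3.0 mM | 3.0 mM |
| temperature | 40 °C | 70 °C | 40 °C | 70 °C | 95 °C | 45 °C |
| remark | run made earlier | run made earlier | run made earlier |  |  |  |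
| time |  |  |  | 30 min | 30 min | 30 min |

| run | time / min | monomer in chains / % | free monomer / % |
|---|---|---|---|
| teal | 8.00 | 13 | 84 |
| teal | 25.0 | 73 | 23 |
| teal | 40.0 | 95 | 4 |
| teal | 60.0 | 92 | 0 |
| teal | 80.0 | 91 | 2 |
| teal | 120 | 70 | 1 |
| teal | 180 | 47 | 0 |
| amber | 5.00 | 66 | 2 |
| amber | 10.0 | 21 | 0 |
| amber | 15.0 | 4 | 0 |
| amber | 20.0 | 0 | 1 |
| amber | 25.0 | 2 | 2 |
| amber | 30.0 | 0 | 0 |
| amber | 40.0 | 1 | 0 |
| green | 12.0 | 51 | 47 |
| green | 20.0 | 86 | 17 |
| green | 40.0 | 95 | 1 |
| green | 80.0 | 69 | 3 |
| green | 180 | 12 | 0 |

(each reading ± 2 percentage points)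

- what was read earlier has a scatter of 2 percentage points, one standard deviation

- the best flask by amount of monomer in chains, in percent of the free monomer charged; "all alike" if 1.5 percentage points covers them all (noon / autumn / dusk / all alike)
- amount of monomer in chains at the end, in percent of the free monomer charged, noon
- amount of monomer in chains at the end, in percent of the free monomer charged, autumn
- amount of monomer in chains at the end, in percent of the free monomer charged, dusk

Why squared? U is the intermediate of a consecutive reaction, and its decay steepens. In the amber readings ln U drops 1.15 from 5.00 min to 10.0 min, then 1.66 over the equal step after it.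

How do you get τ? From two readings past the peak: τ squared is the difference of the squared times over ln(U early/U late). These readings give 198 min for teal, 122 min for green and 8.09 min for amber.

Does n follow the pre-initiator? If it does, teal over green should be 1.41. It reads 1.62, although green also holds twice the free monomer. With this scatter I accept it.

Noon, then? Amber scaled to 3.0 mM gives τ = 11.4 min, so n = 6.87 and U is about 0.104%. Autumn is hotter, so I expect less.

Dusk? Per unit of pre-initiator, the loss read in amber is 113 times the loss read in green. Dusk stands 0.167 of the way from green's temperature to amber's and holds green's pre-initiator. Taken as exponential in temperature, that makes the loss 2.20 times green's. The loss time of dusk is τ = 82.2 min, so n = 0.133 and U is about 87.5%.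

The weak spot? That count assumes the free monomer is in chains early. The same rule on green's free monomer gives a use time of 15.0 min, shorter than the dusk loss time.

The forecast says dusk, with noon 1% and autumn 0%, and it gives dusk 88%, on the ground that “Monomer is consumed well before 30 min”. My noon figure is lower than its number.

The flasks give 4.10% for noon, 0.00608% for autumn and 92.1% for dusk, so the best is dusk.

    free monomer + initiator → living end + monomer in chains (k = 1.16 L mol⁻¹ s⁻¹, Ea = 61.0 kJ mol⁻¹)
    free monomer + living end → monomer in chains + living end, rate k2*[living end]*[free monomer] (k = 33.9 L mol⁻¹ s⁻¹, Ea = 51.0 kJ mol⁻¹)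
    living end + transfer agent → dead chain (kL = 0.855 L mol⁻¹ s⁻¹, Ea = 55.0 kJ mol⁻¹)
    pre-initiator → initiator (k = 0.00398 s⁻¹, Ea = 92.0 kJ mol⁻¹)
    initiator + monomer in chains → initiator + over-reaction product (k = 1.29 L mol⁻¹ s⁻¹, Ea = 52.0 kJ mol⁻¹)
    (constants at 70 °C)

Dusk holds 92.1% of monomer in chains at 30.0 min. Free monomer there is down to 0.154%, and monomer in chains is made at 0.0488 of the rate at which it is used up, so it is already falling. Read the same dusk flask at 2.0 h: the loss time 82.2 min gives n = 2.13, which leaves 11.9%, and the flask holds 9.67%.

Readings and results were generated by integration for substances that don't exist, noise included.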